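## The problem

Target 20 is a diaryl ether whose oxygen joins C8 of a 6-hydroxy-3-pentylisocoumarin (ring A is the benzo ring C4a–C8a, ring B the pyranone with O2, C1, C3 and C4) to C5' of an olivetolic acid unit (ring C: C1' carboxyl, C2' hydroxyl, C4' hydroxyl, C6' pentyl). The molecule has no stereocenter, so the task is one of regiochemistry and of joining two crowded arenes. On ring C the ether oxygen lies between the C4' hydroxyl and the C6' pentyl chain, and on ring A it is ortho to C8a, which carries the lactone carbonyl, so a copper- or palladium-mediated etherification of a doubly ortho-substituted phenol with an ortho-substituted aryl halide is the weak spot of a conventional plan. Ring A is 1,2,3,5-tetrasubstituted and ring C pentasubstituted, so every substituent has to be placed by its neighbours, not by late electrophilic substitution. The free 2,4-dihydroxybenzoic acid of ring C loses CO2 on heating, most readily in acid, and the enol lactone of ring B opens with hydroxide, alkoxides and amines; both must be unveiled late and without acyl-transfer conditions. The feature that opens the chosen key step is on ring A: the ether oxygen on C8 and the carbonyl carbon C1 on C8a sit on adjacent carbons, and C4a, on the other side of C8a, bears C4. A nucleophile and an electrophile on neighbouring ring carbons is the pattern left by addition across an aryne, and a chlorine on C4a can steer that addition and later be exchanged for the C4–C3 unit.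

## Retrosynthesis

Target 20 is traced to trimethyl ether acid 19 by cutting three aryl O–methyl bonds, and 19 to its methyl ester 18 by cutting the ester O–methyl bond. Methyl is chosen over benzyl or silyl groups because the protecting groups must survive a Lewis-acid formylation, a peracid, fluoride, a carbonate-mediated palladium coupling and hot acid. The ester is cleaved before the ethers so that the ring C carboxyl is set free while C2' and C4' are still methoxy groups, where the benzoate is not prone to decarboxylation. The free resorcylic acid then appears only in the last, cold operation. Both forward reactions must attack the methyl carbon and not an acyl carbon, since acyl attack would open ring B.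

Ring B of 18 is opened at O2–C3 to give ortho-alkynyl ester 17, and 17 is cut at C4a–C4 into aryl chloride 15 and hept-1-yne (16). The alternative of growing ring B from a benzylic methyl group would need a strong base beside two aryl esters. The alkyne brings C3, C4 and the pentyl chain in one commercial piece and uses the chlorine that the key step needs anyway. The forward cyclization must be 6-endo. It is run on the methyl ester under acid, so that a free carboxylate, which adds 5-exo under base, never sits beside the alkyne. For that reason acid 14 is first converted to diester 15.

Acid 14 is cut at C8–O and at C8a–C1 into silyl triflate 5, phenol 10 and carbon dioxide (11). Cutting only the C8–O bond would demand a crowded metal-mediated etherification with an electrophile that already carries C1. The double cut removes C1 as CO2 and turns the ether formation into an addition to aryne 13, which needs no metal and is little affected by ortho substituents. The precursors are far simpler: a trisubstituted benzene and a phenol that already carries every substituent of ring C. The forward reaction must put the oxygen on C8 and the carboxyl on C8a, and the aryl anion must meet CO2 before it finds a proton or loses chloride. The chlorine on C4a, a dry preformed cesium phenoxide 12 and a CO2 atmosphere are there to secure this.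

Silyl triflate 5 is cut at its C–Si and O–S bonds and traced through lithium phenoxide 4 and silyl ether 3 to bromophenol 2, and 2 at its C–Br bond to 2-chloro-4-methoxyphenol (1). The phenol hydroxyl of 1 directs bromine to its one free ortho position, and that oxygen then becomes the triflate leaving group. The bromine site receives silicon by an oxygen-to-carbon silyl shift. The forward sequence asks only that bromine, not chlorine, undergoes exchange with the alkyllithium.

Phenol 10 is cut at its C3–O bond to aldehyde 8 (through formate 9), 8 at the C–CHO bond to dimethyl ether 7, and 7 at two O–methyl bonds to methyl 2,4-dihydroxy-6-pentylbenzoate (6). Compound 6 already holds the ester, the pentyl chain and both oxygens of ring C in the right places. Only one oxygen has to be added, at the position para to one methoxy group and next to the pentyl chain. Formylation must go there and not between the two methoxy groups.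

## Roads not taken

Alternative 1: Ring C is cut at C4'–C3', C1'–C2' and C4'–C5' and grown last by a Danheiser benzannulation. In the forward step an alpha-diazo ketone that already carries the isocoumarin-8-yloxy group is irradiated. Wolff rearrangement gives an aryloxy-substituted vinylketene, which adds an alkoxyalkyne by [2+2] cycloaddition. The cyclobutenone opens to a dienylketene and closes by 6π electrocyclization to phenol A1. The merits are real. The ether C–O bond is made early on an open-chain carbon and not between two crowded arenes, the substitution pattern of ring C follows from connectivity, and every event belongs to a known reaction type. On precedent this road is ahead of the chosen plan, whose key step is untested. The weak points are specific to this target. A1 carries hydrogen at C1', so the carboxyl must still be introduced on a fully elaborated, electron-rich phenol, with C3' (between two oxygens) competing. The diazo ketone has to be made and photolysed beside the isocoumarin chromophore. Rings A and B must be complete before ring C is begun, which makes the sequence long and linear. Against the better precedent the chosen plan sets a ring C that arrives with its carboxyl in place from a catalogue ester, two short convergent branches, and no late C–H carboxylation.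

Alternative 2: Rings A and B are cut together at C4a–C8a and C5–C6, and the ether at C8–O, in a hexadehydro-Diels–Alder cascade. Heating an ester-tethered triyne would close both rings and leave a C7–C8 aryne. The ring C phenol adds its O–H across it, with oxygen going to C8 away from the C6 alkoxy group, to give A2. In bonds and rings formed per step this road is clearly better than the chosen one: A2 is the 6-ethoxy analogue of 18, which the chosen route reaches only three steps after its key step. The reaction needs no reagent, and the alkoxy group directs the phenol correctly. The difficulty is the triyne. It combines an alkoxy-substituted diyne with a Z-configured enol ester of an enyne, both labile and laborious to assemble. The tether closes a six-membered ring through an ester that prefers the unreactive conformation, so a high temperature would be needed for a fragile substrate. The hindered phenol must also outcompete every other fate of the aryne. Against the superior convergence of the cascade the chosen plan sets partners that are two and three steps from catalogue compounds and an aryne generated at or below room temperature.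

Alternative 3: Ring C is cut at C1'–C6' and C2'–C3' and built as a cyclohexane-1,3-dione that is aromatized later. An alkoxide base adds a malonate diester to the beta carbon of an alpha-aryloxy enone, and the methyl ketone enolate then closes the ring by Claisen condensation to give A3. This is the classical route to 5-alkylresorcylates. Its reagents are cheaper and its chemistry older than anything in the chosen plan, the ether bond is formed early at an unhindered carbon, and the three stereocenters of A3 disappear on aromatization and need no control. Three weak points count against it here.
- The enone bears an oxygen donor on its alpha carbon and an alkyl group on its beta carbon, which makes it a poor acceptor.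
- The dehydrogenation of A3 calls for a halogenating oxidant beside an electron-rich aryl ether ring that competes for it.
- Ring A in A3 carries only a methyl group on C4a, so ring B would still have to be built by benzylic deprotonation and acylation beside two esters.

The chosen plan is shorter after its key step and installs ring C already aromatic. It concedes to this alternative the cost of reagents and the certainty of the individual reaction types.

Key step: step 6

Remark on the chemistry: the target has no stereocenter, so no step needs stereocontrol; compounds 1, 6, 11 and 16 are taken to be catalogue chemicals.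

## Route

Step 1
Reactants: 1 2-chloro-4-methoxyphenol
Product: 2 2-bromo-6-chloro-4-methoxyphenol
Conditions: NBS (1.05 equiv), i-Pr2NH (10 mol %), CH2Cl2, 0 °C
Reagents that add atoms: N-bromosuccinimide, O=C1CCC(=O)N1Br
Why: Electrophilic aromatic bromination; the hydroxyl group is the strongest director and its para position is blocked by the methoxy group, so bromine should enter the one free ortho position, and amine catalysis reinforces ortho delivery.

Step 2
Reactants: 2 2-bromo-6-chloro-4-methoxyphenol
Product: 5 2-chloro-4-methoxy-6-(trimethylsilyl)phenyl trifluoromethanesulfonate, via O-trimethylsilyl ether 3 (not isolated), via lithium 6-silylphenoxide 4 (not isolated)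
Conditions: HMDS, THF, reflux, then evaporation; n-BuLi, THF, −95 → −78 °C; Tf2O, −78 °C → rt
Reagents that add atoms: hexamethyldisilazane, C[Si](C)(C)N[Si](C)(C)C; trifluoromethanesulfonic anhydride, O=S(=O)(OS(=O)(=O)C(F)(F)F)C(F)(F)F
Why: O-silylation, bromine–lithium exchange, anionic 1,3 oxygen-to-carbon silyl shift (retro-Brook rearrangement) and O-triflation of the resulting phenoxide, the standard one-flask entry to ortho-silylaryl triflates. Exchange at bromine is much faster than at chlorine, and the lithiated carbon is meta to chlorine, so LiCl cannot be eliminated.

Step 3
Reactants: 6 methyl 2,4-dihydroxy-6-pentylbenzoate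
Product: 7 methyl 2,4-dimethoxy-6-pentylbenzoate
Conditions: MeI, K2CO3, DMF, 50 °C
Reagents that add atoms: iodomethane, CI
Why: Williamson O-methylation of both phenols; warm DMF is used because the C2 hydroxyl is hydrogen-bonded to the ester, which itself is inert to carbonate.

Step 4
Reactants: 7 methyl 2,4-dimethoxy-6-pentylbenzoate
Product: 8 methyl 3-formyl-4,6-dimethoxy-2-pentylbenzoate
Conditions: Cl2CHOMe, TiCl4, CH2Cl2, −20 → 0 °C; ice/aq HCl
Reagents that add atoms: dichloromethyl methyl ether, COC(Cl)Cl; water, O
Why: Rieche formylation (Friedel–Crafts type). The ring position between the pentyl chain and a methoxy group (C5 of 7, C3 in the name of 8) is para to one methoxy group and ortho to the other, whereas the only other free position is wedged between two methoxy groups. This is the pattern in which 3,5-dimethoxyalkylbenzenes are formylated next to the alkyl group.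

Step 5
Reactants: 8 methyl 3-formyl-4,6-dimethoxy-2-pentylbenzoate
Product: 10 methyl 3-hydroxy-4,6-dimethoxy-2-pentylbenzoate, via aryl formate 9 (not isolated)
Conditions: mCPBA, CH2Cl2, 0 °C → rt; aq NaHCO3 wash; K2CO3 (cat.), MeOH, rt
Reagents that add atoms: 3-chloroperoxybenzoic acid, O=C(OO)c1cccc(Cl)c1
Why: Dakin-type oxidation: Baeyer–Villiger migration of the aryl group, favoured by the ortho and para methoxy donors, gives formate 9, which is methanolysed under conditions too mild for the hindered benzoate.

Step 6
Reactants: 5 2-chloro-4-methoxy-6-(trimethylsilyl)phenyl trifluoromethanesulfonate; 10 methyl 3-hydroxy-4,6-dimethoxy-2-pentylbenzoate; 11 carbon dioxide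
Product: 14 2-chloro-6-[4,6-dimethoxy-3-(methoxycarbonyl)-2-pentylphenoxy]-4-methoxybenzoic acid, via cesium phenoxide 12 (not isolated), via 3-chloro-5-methoxybenzyne 13 (not isolated)
Conditions: 10, CsOH·H2O (1.0 equiv), MeOH, rt, then evaporation and toluene azeotrope; 5 (1.2 equiv, added slowly), CsF, 18-crown-6, THF, CO2 (1 atm), 0 °C → rt; aq HCl
Reagents that add atoms: carbon dioxide (compound 11), O=C=O
Why: Proposed new method: fluoride attacks silicon of 5 and expels triflate to give aryne 13; the oxygen of the crown-separated phenoxide 12 adds to the aryne carbon remote from chlorine (the future C8), and the aryl anion formed on the carbon next to chlorine (C8a) is carboxylated by dissolved CO2, so that the C8–O and C8a–C1 bonds form in one operation. The closest known reaction type is the three-component coupling of arynes with amines or imines and CO2 to anthranilic acid derivatives, taken together with the fluoride-mediated O-arylation of phenols by arynes and the xanthone synthesis in which a phenoxide–aryne adduct is trapped by a neighbouring ester; an oxygen nucleophile in the CO2 coupling is the untested element. No ring closes and no stereocenter is formed. The selectivity required is regiochemical: the inductively withdrawing chlorine on C4a distorts the aryne so that the remote carbon is the electrophilic one and the negative charge develops beside the halogen, and this bias should outweigh the weak opposite pull of the C6 methoxy group, which sits para to C8a. Carboxylation must beat protonation of the aryl anion, which is served by a water-free preformed phenoxide, by THF in place of a C–H acidic solvent and by a large excess of CO2. It must also beat loss of chloride from the ortho-chloroaryl anion, which the low temperature and the poorer leaving-group ability of chloride compared with bromide should favour. Addition to an aryne needs no metal and is little slowed by the two ortho substituents of 12, the very feature that handicaps a copper or palladium etherification. Slow addition of 5 keeps the aryne dilute so that the product carboxylate is not arylated in turn, and extraction into aqueous base separates 14 from neutral by-products.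

Step 7
Reactants: 14 2-chloro-6-[4,6-dimethoxy-3-(methoxycarbonyl)-2-pentylphenoxy]-4-methoxybenzoic acid
Product: 15 methyl 3-[3-chloro-5-methoxy-2-(methoxycarbonyl)phenoxy]-4,6-dimethoxy-2-pentylbenzoate
Conditions: MeI, K2CO3, DMF, rt
Reagents that add atoms: iodomethane, CI
Why: SN2 O-alkylation of the carboxylate, which is insensitive to the two ortho substituents that would block acid-catalysed esterification. Capping the acid keeps a carboxylate from adding 5-exo to the alkyne under the basic conditions of the next step.

Step 8
Reactants: 15 methyl 3-[3-chloro-5-methoxy-2-(methoxycarbonyl)phenoxy]-4,6-dimethoxy-2-pentylbenzoate; 16 hept-1-yne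
Product: 17 methyl 3-[3-(hept-1-yn-1-yl)-5-methoxy-2-(methoxycarbonyl)phenoxy]-4,6-dimethoxy-2-pentylbenzoate
Conditions: PdCl2(MeCN)2 (3 mol %), XPhos (9 mol %), Cs2CO3, MeCN, 85 °C
Reagents that add atoms: hept-1-yne (compound 16), CCCCCC#C
Why: Copper-free Sonogashira coupling of an aryl chloride; the bulky electron-rich biarylphosphine makes zerovalent palladium insert into the C–Cl bond, which is activated by the ortho ester, and both methyl esters are stable to anhydrous carbonate.

Step 9
Reactants: 17 methyl 3-[3-(hept-1-yn-1-yl)-5-methoxy-2-(methoxycarbonyl)phenoxy]-4,6-dimethoxy-2-pentylbenzoate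
Product: 18 methyl 4,6-dimethoxy-3-[(6-methoxy-1-oxo-3-pentyl-1H-isochromen-8-yl)oxy]-2-pentylbenzoate
Conditions: Cu(OTf)2 (10 mol %), TFA, ClCH2CH2Cl, 80 °C
Reagents that add atoms: none
Why: Acid-promoted 6-endo-dig cyclization of an ortho-alkynyl benzoate ester: the carbonyl oxygen of the ring A ester attacks the activated alkyne at its distal carbon to give an aromatic 1-methoxy-2-benzopyrylium ion, and trifluoroacetate removes the O-methyl group. Only the ester ortho to the alkyne can take part, so the ring C ester is untouched.

Step 10
Reactants: 18 methyl 4,6-dimethoxy-3-[(6-methoxy-1-oxo-3-pentyl-1H-isochromen-8-yl)oxy]-2-pentylbenzoate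
Product: 19 4,6-dimethoxy-3-[(6-methoxy-1-oxo-3-pentyl-1H-isochromen-8-yl)oxy]-2-pentylbenzoic acid
Conditions: LiI, pyridine, reflux; aq HCl
Reagents that add atoms: none
Why: SN2 dealkylation of a hindered methyl ester by iodide at the methyl carbon, which the two ortho substituents do not shield. The enol lactone offers no alkyl carbon for such attack, and the product is a dimethoxybenzoate salt that should not decarboxylate.

Step 11
Reactants: 19 4,6-dimethoxy-3-[(6-methoxy-1-oxo-3-pentyl-1H-isochromen-8-yl)oxy]-2-pentylbenzoic acid
Product: 20 4,6-dihydroxy-3-[(6-hydroxy-1-oxo-3-pentyl-1H-isochromen-8-yl)oxy]-2-pentylbenzoic acid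
Conditions: BBr3 (excess), CH2Cl2, −78 °C → rt; ice-water
Reagents that add atoms: none
Why: Lewis-acid cleavage of the three aryl methyl ethers, with the diaryl ether and the enol lactone inert to BBr3. The liberated salicylic acid is held as a boron chelate until a cold quench, which should prevent protodecarboxylation.

## Compound list

1 | 2-chloro-4-methoxyphenol | COc1ccc(O)c(Cl)c1 | starting material
2 | 2-bromo-6-chloro-4-methoxyphenol | COc1cc(Cl)c(O)c(Br)c1 | intermediate
3 | (2-bromo-6-chloro-4-methoxyphenoxy)trimethylsilane | COc1cc(Cl)c(O[Si](C)(C)C)c(Br)c1 | intermediate
4 | lithium 2-chloro-4-methoxy-6-(trimethylsilyl)phenolate | COc1cc(Cl)c([O-])c([Si](C)(C)C)c1.[Li+] | intermediate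
5 | 2-chloro-4-methoxy-6-(trimethylsilyl)phenyl trifluoromethanesulfonate | COc1cc(Cl)c(OS(=O)(=O)C(F)(F)F)c([Si](C)(C)C)c1 | intermediate
6 | methyl 2,4-dihydroxy-6-pentylbenzoate | CCCCCc1cc(O)cc(O)c1C(=O)OC | starting material
7 | methyl 2,4-dimethoxy-6-pentylbenzoate | CCCCCc1cc(OC)cc(OC)c1C(=O)OC | intermediate
8 | methyl 3-formyl-4,6-dimethoxy-2-pentylbenzoate | CCCCCc1c(C=O)c(OC)cc(OC)c1C(=O)OC | intermediate
9 | methyl 3-(formyloxy)-4,6-dimethoxy-2-pentylbenzoate | CCCCCc1c(OC=O)c(OC)cc(OC)c1C(=O)OC | intermediate
10 | methyl 3-hydroxy-4,6-dimethoxy-2-pentylbenzoate | CCCCCc1c(O)c(OC)cc(OC)c1C(=O)OC | intermediate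
11 | carbon dioxide | O=C=O | starting material
12 | cesium 4,6-dimethoxy-3-(methoxycarbonyl)-2-pentylphenolate | CCCCCc1c([O-])c(OC)cc(OC)c1C(=O)OC.[Cs+] | intermediate
13 | 3-chloro-5-methoxybenzyne | COC1=CC#CC(Cl)=C1 | intermediate
14 | 2-chloro-6-[4,6-dimethoxy-3-(methoxycarbonyl)-2-pentylphenoxy]-4-methoxybenzoic acid | COc1cc(Cl)c(C(=O)O)c(Oc2c(OC)cc(OC)c(C(=O)OC)c2CCCCC)c1 | intermediate
15 | methyl 3-[3-chloro-5-methoxy-2-(methoxycarbonyl)phenoxy]-4,6-dimethoxy-2-pentylbenzoate | COc1cc(Cl)c(C(=O)OC)c(Oc2c(OC)cc(OC)c(C(=O)OC)c2CCCCC)c1 | intermediate
16 | hept-1-yne | CCCCCC#C | starting material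
17 | methyl 3-[3-(hept-1-yn-1-yl)-5-methoxy-2-(methoxycarbonyl)phenoxy]-4,6-dimethoxy-2-pentylbenzoate | CCCCCC#Cc1cc(OC)cc(Oc2c(OC)cc(OC)c(C(=O)OC)c2CCCCC)c1C(=O)OC | intermediate
18 | methyl 4,6-dimethoxy-3-[(6-methoxy-1-oxo-3-pentyl-1H-isochromen-8-yl)oxy]-2-pentylbenzoate | CCCCCc1cc2cc(OC)cc(Oc3c(OC)cc(OC)c(C(=O)OC)c3CCCCC)c2c(=O)o1 | intermediate
19 | 4,6-dimethoxy-3-[(6-methoxy-1-oxo-3-pentyl-1H-isochromen-8-yl)oxy]-2-pentylbenzoic acid | CCCCCc1cc2cc(OC)cc(Oc3c(OC)cc(OC)c(C(=O)O)c3CCCCC)c2c(=O)o1 | intermediate
20 | 4,6-dihydroxy-3-[(6-hydroxy-1-oxo-3-pentyl-1H-isochromen-8-yl)oxy]-2-pentylbenzoic acid | CCCCCc1cc2cc(O)cc(Oc3c(O)cc(O)c(C(=O)O)c3CCCCC)c2c(=O)o1 | target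

## Step count and risks

Total step count: 11. Longest linear sequence: 9 steps (6 → 7 → 8 → 10 → 14 → 15 → 17 → 18 → 19 → 20, steps 3 to 11). The branch from 1 to 5 adds 2 steps.

Step 6 (key step, new method). Four processes can divert it:
- protonation of the C8a aryl anion before it meets CO2;
- reversible carbonation of the phenoxide oxygen by CO2, which lowers its nucleophilicity towards the aryne;
- expulsion of chloride from the ortho-chloroaryl anion;
- arylation of the product carboxylate by a second aryne.

The fallback uses known reactions only, sets out from 10 and returns at 14. 1-Chloro-3-fluoro-5-methoxybenzene is lithiated between the two halogens with LiN(i-Pr)2 in THF at −78 °C and formylated with DMF to give 2-chloro-6-fluoro-4-methoxybenzaldehyde F1. Phenol 10 then displaces the fluoride of F1, which lies ortho to the aldehyde, by nucleophilic aromatic substitution (Cs2CO3, DMF, 100 °C; fluoride leaves far faster than chloride) to give methyl 3-(3-chloro-2-formyl-5-methoxyphenoxy)-4,6-dimethoxy-2-pentylbenzoate F2. Pinnick oxidation (NaClO2, NaH2PO4, 2-methylbut-2-ene, t-BuOH/H2O) converts F2 into 14, and the route resumes at step 7.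

Step 4. The Lewis acid may strip the methyl ether that is chelated to the ester, and attack at the position between the two methoxy groups may compete on this ester-deactivated ring. The fallback sets out from 7 and returns at 10, replacing steps 4 and 5. Bromination with NBS in MeCN, which is strongly para-selective for methoxyarenes and uses no Lewis acid, should give methyl 3-bromo-4,6-dimethoxy-2-pentylbenzoate F3. Miyaura borylation of F3 (B2pin2, Pd(OAc)2, SPhos, KOAc, dioxane, 90 °C) gives methyl 4,6-dimethoxy-2-pentyl-3-(4,4,5,5-tetramethyl-1,3,2-dioxaborolan-2-yl)benzoate F4. Oxidation of the C–B bond of F4 (NaBO3·4H2O, THF/H2O, rt) delivers 10.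

Step 8. Transfer of the alkyne to palladium under carbonate conditions may be slow at the temperature an aryl chloride requires, so that oligomerization of the terminal alkyne and hydrodechlorination compete. The fallback sets out from 15 and 16 and returns at 17. Hept-1-yne is deprotonated (n-BuLi, THF, −78 °C) and transmetalated with ZnCl2 to hept-1-yn-1-ylzinc chloride F5. F5 is coupled with 15 in a Negishi reaction (Pd(OAc)2, XPhos, THF, 60 °C), where transmetalation is fast and no free alkyne or base is present.

Step 9. Removal of the O-methyl group from the benzopyrylium intermediate may lag behind its hydrolytic opening to a keto ester, and some 5-exo closure is possible. The fallback sets out from 17 and returns at 18. Iodocyclization with I2 (CH2Cl2, rt), a reliably 6-endo electrophilic cyclization in which iodide takes the methyl group, gives methyl 3-[(4-iodo-6-methoxy-1-oxo-3-pentyl-1H-isochromen-8-yl)oxy]-4,6-dimethoxy-2-pentylbenzoate F6. The C4 iodine of F6 is then removed by palladium-catalysed transfer hydrogenolysis (Pd(OAc)2, PPh3, HCO2H, Et3N, DMF, 60 °C) to give 18.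

Step 10. Prolonged heating in pyridine may degrade the enol lactone, or the dealkylation may stall on the crowded ester. The fallback sets out from 18 and returns at 20, replacing steps 10 and 11. BBr3 (CH2Cl2, −78 °C → rt) is applied first and cleaves the three ethers while the carboxyl stays masked. The product is methyl 4,6-dihydroxy-3-[(6-hydroxy-1-oxo-3-pentyl-1H-isochromen-8-yl)oxy]-2-pentylbenzoate F7, unless the Lewis acid already removes the ester methyl by the same alkyl–oxygen pathway and gives 20 directly. F7 is then dealkylated with LiI in refluxing ethyl acetate, without pyridine and at lower temperature, to give 20.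

## Further compounds

F1 | step 6 | 2-chloro-6-fluoro-4-methoxybenzaldehyde | COc1cc(F)c(C=O)c(Cl)c1
F2 | step 6 | methyl 3-(3-chloro-2-formyl-5-methoxyphenoxy)-4,6-dimethoxy-2-pentylbenzoate | COc1cc(Cl)c(C=O)c(Oc2c(OC)cc(OC)c(C(=O)OC)c2CCCCC)c1
F3 | step 4 | methyl 3-bromo-4,6-dimethoxy-2-pentylbenzoate | CCCCCc1c(Br)c(OC)cc(OC)c1C(=O)OC
F4 | step 4 | methyl 4,6-dimethoxy-2-pentyl-3-(4,4,5,5-tetramethyl-1,3,2-dioxaborolan-2-yl)benzoate | CCCCCc1c(B2OC(C)(C)C(C)(C)O2)c(OC)cc(OC)c1C(=O)OC
F5 | step 8 | hept-1-yn-1-ylzinc chloride | CCCCCC#C[Zn]Cl
F6 | step 9 | methyl 3-[(4-iodo-6-methoxy-1-oxo-3-pentyl-1H-isochromen-8-yl)oxy]-4,6-dimethoxy-2-pentylbenzoate | CCCCCc1oc(=O)c2c(Oc3c(OC)cc(OC)c(C(=O)OC)c3CCCCC)cc(OC)cc2c1I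
F7 | step 10 | methyl 4,6-dihydroxy-3-[(6-hydroxy-1-oxo-3-pentyl-1H-isochromen-8-yl)oxy]-2-pentylbenzoate | CCCCCc1cc2cc(O)cc(Oc3c(O)cc(O)c(C(=O)OC)c3CCCCC)c2c(=O)o1
A1 | alternative 1 | 8-(4-ethoxy-2-hydroxy-6-pentylphenoxy)-6-methoxy-3-pentyl-1H-isochromen-1-one | CCOc1cc(O)c(Oc2cc(OC)cc3cc(CCCCC)oc(=O)c23)c(CCCCC)c1
A2 | alternative 2 | methyl 3-[(6-ethoxy-1-oxo-3-pentyl-1H-isochromen-8-yl)oxy]-4,6-dimethoxy-2-pentylbenzoate | CCCCCc1cc2cc(OCC)cc(Oc3c(OC)cc(OC)c(C(=O)OC)c3CCCCC)c2c(=O)o1
A3 | alternative 3 | methyl 5-[5-methoxy-2-(methoxycarbonyl)-3-methylphenoxy]-2,4-dioxo-6-pentylcyclohexane-1-carboxylate (racemic, all-trans, one enantiomer drawn) | CCCCC[C@@H]1[C@@H](Oc2cc(OC)cc(C)c2C(=O)OC)C(=O)CC(=O)[C@H]1C(=O)OC
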